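**Plan**

- The target is 7-hydroxy-6-methoxy-3-(3,4,5-trimethoxyphenyl)chromen-4-one. O1 and C4 of ring C are bonded to the neighbouring ring A carbons C8a and C4a, so both bonds can be traced to the two ends of one aryne.
- Cuts: C5-H and O7-H go back to C5-Cl and O7-benzyl. Then O1-C8a and C4-C4a are cut together, giving an aryne and a C2-C3-C4 enol ester that carries ring B. Last, C2-C3 is cut to methyl formate and an arylacetate.
- Forward, ring A is bought as 5-chlorovanillin and dressed in six steps. A bromine set early between CHO and Cl marks the carbon that receives silicon, and the formyl carbon is exchanged for the triflate oxygen.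
- Ring B is bought with the arylacetate, which is formylated. Ring C is the only ring built and closes in the aryne step. One hydrogenolysis then removes chlorine and benzyl.
- The target has no stereocentre. The only stereochemical element is the Z geometry of the enol(ate), held by hydrogen bond or caesium chelation, which keeps the ester beside the attacking oxygen.

Key step: step 8

Assumption: the formylated ester is handled and drawn as its hydrogen-bonded Z enol; the formyl tautomer in equilibrium with it gives the same enolate. Chromone numbering is used for the target and the aryne adducts.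

**Route**

Step 1
Reactants: 1 5-chlorovanillin (3-chloro-4-hydroxy-5-methoxybenzaldehyde)
Product: 2 2-bromo-3-chloro-4-hydroxy-5-methoxybenzaldehyde
Conditions: Br2 (1.2 equiv), Fe powder (cat.), AcOH, 25 to 60 °C
Reagents that add atoms: bromine, BrBr
Why: Electrophilic aromatic bromination: all positions ortho and para to the free OH are filled, so the methoxy group directs to its open para position, the carbon between CHO and Cl, which is the site 5-bromovanillin offers to a second bromine.

Step 2
Reactants: 2 2-bromo-3-chloro-4-hydroxy-5-methoxybenzaldehyde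
Product: 3 2-bromo-3-chloro-4,5-dihydroxybenzaldehyde
Conditions: AlCl3 (1.3 equiv), pyridine (4.5 equiv), CH2Cl2, reflux; aq. HCl
Reagents that add atoms: none
Why: Lewis-acid cleavage of an aryl methyl ether assisted by the neighbouring phenol: aluminium binds the phenoxide and the adjacent methoxy oxygen in a five-membered chelate and pyridine takes the activated methyl group in an SN2 step, leaving the aldehyde and both halogens untouched.

Step 3
Reactants: 3 2-bromo-3-chloro-4,5-dihydroxybenzaldehyde
Product: 4 2-bromo-3-chloro-5-hydroxy-4-methoxybenzaldehyde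
Conditions: MeI (1.2 equiv), Li2CO3 (1.1 equiv), DMF, 45 °C
Reagents that add atoms: iodomethane, CI
Why: Williamson methylation under acidity control: the 4-OH, para to the formyl group and ortho to chlorine, is clearly the more acidic, so the weak base ionises only this oxygen and MeI alkylates it, as is usual for 3,4-dihydroxybenzaldehydes.

Step 4
Reactants: 4 2-bromo-3-chloro-5-hydroxy-4-methoxybenzaldehyde
Product: 5 5-(benzyloxy)-2-bromo-3-chloro-4-methoxybenzaldehyde
Conditions: BnBr, K2CO3, DMF, rt
Reagents that add atoms: benzyl bromide, BrCc1ccccc1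
Why: Williamson benzylation of the single remaining phenol, with no competing nucleophilic site.

Step 5
Reactants: 5 5-(benzyloxy)-2-bromo-3-chloro-4-methoxybenzaldehyde
Product: 7 5-(benzyloxy)-2-bromo-3-chloro-4-methoxyphenol, via aryl formate 6 (not isolated)
Conditions: mCPBA, CH2Cl2, 40 °C; then K2CO3 (cat.), MeOH, rt
Reagents that add atoms: 3-chloroperbenzoic acid, OOC(=O)c1cccc(Cl)c1
Why: Baeyer-Villiger oxidation of an alkoxy-substituted benzaldehyde: the aryl group with its para methoxy group migrates in preference to hydride to give formate 6, and mild methanolysis cleaves it without touching the benzyl ether or the halogens.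

Step 6
Reactants: 7 5-(benzyloxy)-2-bromo-3-chloro-4-methoxyphenol
Product: 11 5-(benzyloxy)-3-chloro-4-methoxy-2-(trimethylsilyl)phenyl trifluoromethanesulfonate, via trimethylsilyl ether 8 (not isolated), via aryllithium 9 (not isolated), via lithium 2-silylphenoxide 10 (not isolated)
Conditions: HMDS, THF, 70 °C, evaporate; n-BuLi (1.1 equiv), THF, -100 to -80 °C; Tf2O (1.2 equiv), -100 °C to rt
Reagents that add atoms: hexamethyldisilazane, C[Si](C)(C)N[Si](C)(C)C; trifluoromethanesulfonic anhydride, O=S(=O)(OS(=O)(=O)C(F)(F)F)C(F)(F)F
Why: O-silylation, bromine-lithium exchange, retro-Brook 1,3-shift of silicon from oxygen to carbon and triflation of the phenoxide form the standard one-flask entry to ortho-silylaryl triflates; exchange at bromine is much faster than attack on C-Cl or the benzylic CH2, and at or below -80 °C the intramolecular silyl shift should outrun loss of LiCl from 9.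

Step 7
Reactants: 12 methyl 3,4,5-trimethoxyphenylacetate; 13 methyl formate
Product: 14 methyl (Z)-3-hydroxy-2-(3,4,5-trimethoxyphenyl)acrylate
Conditions: NaH (2.5 equiv), 13 (5 equiv), THF, 0 °C to rt; aq. HCl
Reagents that add atoms: none
Why: Crossed Claisen condensation (formylation) of an arylacetate with a non-enolisable formate, driven by formation of the stabilised sodium enolate; acidification gives the enol, which adopts the hydrogen-bonded Z form.

Step 8
Reactants: 11 5-(benzyloxy)-3-chloro-4-methoxy-2-(trimethylsilyl)phenyl trifluoromethanesulfonate; 14 methyl (Z)-3-hydroxy-2-(3,4,5-trimethoxyphenyl)acrylate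
Product: 18 7-(benzyloxy)-5-chloro-6-methoxy-3-(3,4,5-trimethoxyphenyl)-4H-chromen-4-one, via caesium enolate 15 (not isolated), via aryne 16 (not isolated), via arylcaesium adduct 17 (not isolated)
Conditions: 14 (1.5 equiv), dry CsF (4 equiv), THF, 65 °C; 11 added slowly by syringe pump
Reagents that add atoms: none
Why: Proposed new method: fluoride attacks the silicon of 11 and triflate leaves to give aryne 16, the oxygen of caesium enolate 15 adds to C8a, and the aryl anion 17 that results at C4a attacks the cis ester carbonyl and expels methoxide, so that O1-C8a and C4-C4a form in one operation. The closest known reaction type is the union of arynes with salicylate esters to give xanthones (phenoxide addition followed by intramolecular acyl substitution), and the present case replaces the phenoxide by its vinylogue, a 3-oxidoacrylate. Ring C closes in a 6-exo-trig acyl substitution and no stereocentre is created. The site selectivity on the aryne rests on the C5 chlorine, whose inductive pull distorts the triple bond so that the remote carbon C8a is the electrophilic end and the charge builds up at C4a beside chlorine, while the C6 and C7 oxygens lie meta and para to the two aryne carbons in opposite senses and cancel each other. Attack through oxygen and not carbon is favoured by the fully substituted, aryl-shielded enolate carbon, in line with the O-alkylation that 2-aryl-3-hydroxyacrylates normally show, and THF is preferred to a polar solvent so that caesium bridges enolate oxygen and ester carbonyl and holds the Z geometry, the only one from which 17 can cyclise. Slow addition of 11 to an excess of 15 keeps the aryne concentration low and limits its capture by the released methoxide or by a second aryne.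

Step 9
Reactants: 18 7-(benzyloxy)-5-chloro-6-methoxy-3-(3,4,5-trimethoxyphenyl)-4H-chromen-4-one
Product: 19 7-hydroxy-6-methoxy-3-(3,4,5-trimethoxyphenyl)-4H-chromen-4-one
Conditions: H2 (1 atm), 10% Pd/C, Et3N (2 equiv), MeOH-THF, rt, stopped after two equivalents of H2
Reagents that add atoms: none
Why: Catalytic hydrogenolysis: Pd/C cleaves the phenolic benzyl ether and, with Et3N as HCl acceptor, hydrodechlorinates the C5-Cl bond that the ortho carbonyl activates, while control of the hydrogen uptake should spare the C2-C3 double bond.

**Compound list**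

1 | 5-chlorovanillin (3-chloro-4-hydroxy-5-methoxybenzaldehyde) | COc1cc(C=O)cc(Cl)c1O | starting material
2 | 2-bromo-3-chloro-4-hydroxy-5-methoxybenzaldehyde | COc1cc(C=O)c(Br)c(Cl)c1O | intermediate
3 | 2-bromo-3-chloro-4,5-dihydroxybenzaldehyde | O=Cc1cc(O)c(O)c(Cl)c1Br | intermediate
4 | 2-bromo-3-chloro-5-hydroxy-4-methoxybenzaldehyde | COc1c(O)cc(C=O)c(Br)c1Cl | intermediate
5 | 5-(benzyloxy)-2-bromo-3-chloro-4-methoxybenzaldehyde | COc1c(OCc2ccccc2)cc(C=O)c(Br)c1Cl | intermediate
6 | 5-(benzyloxy)-2-bromo-3-chloro-4-methoxyphenyl formate (not isolated) | COc1c(OCc2ccccc2)cc(OC=O)c(Br)c1Cl | intermediate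
7 | 5-(benzyloxy)-2-bromo-3-chloro-4-methoxyphenol | COc1c(OCc2ccccc2)cc(O)c(Br)c1Cl | intermediate
8 | [5-(benzyloxy)-2-bromo-3-chloro-4-methoxyphenoxy]trimethylsilane (not isolated) | COc1c(OCc2ccccc2)cc(O[Si](C)(C)C)c(Br)c1Cl | intermediate
9 | [4-(benzyloxy)-2-chloro-3-methoxy-6-(trimethylsilyloxy)phenyl]lithium (not isolated) | COc1c(OCc2ccccc2)cc(O[Si](C)(C)C)c([Li])c1Cl | intermediate
10 | lithium 5-(benzyloxy)-3-chloro-4-methoxy-2-(trimethylsilyl)phenoxide (not isolated) | COc1c(OCc2ccccc2)cc([O-])c([Si](C)(C)C)c1Cl.[Li+] | intermediate
11 | 5-(benzyloxy)-3-chloro-4-methoxy-2-(trimethylsilyl)phenyl trifluoromethanesulfonate | COc1c(Cl)c([Si](C)(C)C)c(OS(=O)(=O)C(F)(F)F)cc1OCc1ccccc1 | intermediate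
12 | methyl 3,4,5-trimethoxyphenylacetate | COC(=O)Cc1cc(OC)c(OC)c(OC)c1 | starting material
13 | methyl formate | COC=O | starting material
14 | methyl (Z)-3-hydroxy-2-(3,4,5-trimethoxyphenyl)acrylate | COC(=O)/C(=C\O)c1cc(OC)c(OC)c(OC)c1 | intermediate
15 | caesium (Z)-3-methoxy-3-oxo-2-(3,4,5-trimethoxyphenyl)prop-1-en-1-olate (not isolated) | COC(=O)/C(=C\[O-])c1cc(OC)c(OC)c(OC)c1.[Cs+] | intermediate
16 | 5-(benzyloxy)-3-chloro-4-methoxy-1,2-didehydrobenzene (not isolated) | COC1=C(Cl)C#CC=C1OCc1ccccc1 | intermediate
17 | methyl (Z)-3-[5-(benzyloxy)-2-caesio-3-chloro-4-methoxyphenoxy]-2-(3,4,5-trimethoxyphenyl)acrylate (not isolated) | COC(=O)/C(=C\Oc1cc(OCc2ccccc2)c(OC)c(Cl)[c-]1)c1cc(OC)c(OC)c(OC)c1.[Cs+] | intermediate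
18 | 7-(benzyloxy)-5-chloro-6-methoxy-3-(3,4,5-trimethoxyphenyl)-4H-chromen-4-one | COc1c(Cl)c2c(=O)c(-c3cc(OC)c(OC)c(OC)c3)coc2cc1OCc1ccccc1 | intermediate
19 | 7-hydroxy-6-methoxy-3-(3,4,5-trimethoxyphenyl)-4H-chromen-4-one | COc1cc2c(=O)c(-c3cc(OC)c(OC)c(OC)c3)coc2cc1O | target

Total step count: 9. Longest linear sequence: 8 (steps 1 to 6, 8 and 9); step 7 is the side branch.

**Steps most likely to fail**

1. Step 8 (new method).
   - What may go wrong:
     - The ambident enolate may attack through carbon, after which the aryl anion would add to the formyl group and the C-C bond would break (acyl-alkylation pathway).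
     - The enolate may lose its chelated Z geometry, so that the aryl anion cannot reach the ester and is only protonated.
     - The aryl anion may expel the neighbouring chloride.
     - Released methoxide may add to C2 of the product and open ring C.
   - Fallback (known deoxybenzoin chemistry, no aryne): it sets out from 7 and 12 and rejoins the route at target 19. Exhaustive hydrogenolysis of 7 (H2, 10% Pd/C, Et3N, MeOH) strips bromine, chlorine and benzyl and should give 4-methoxybenzene-1,3-diol F1. Saponification of 12 (LiOH, THF-H2O) gives 3,4,5-trimethoxyphenylacetic acid F2. Friedel-Crafts acylation of F1 with F2 in BF3·OEt2 at 85 °C occurs ortho to one hydroxyl and para to the other and should give 1-(2,4-dihydroxy-5-methoxyphenyl)-2-(3,4,5-trimethoxyphenyl)ethan-1-one F3. A Vilsmeier-type one-carbon insertion (DMF, MsCl, BF3·OEt2, 60 °C) then formylates the activated methylene and closes ring C through O1-C2, which leads directly to 19.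

2. Step 6.
   - What may go wrong: the aryllithium sits beside chlorine and may lose lithium chloride before silicon has moved. Butyllithium may also attack silicon or the benzylic CH2 in place of bromine.
   - Fallback (no organolithium; silicon is brought in by cross-coupling at the aldehyde stage): it sets out from 5 and rejoins at 11. The ortho formyl group activates the C-Br bond of 5 towards zerovalent palladium. Palladium-catalysed silylation with hexamethyldisilane (Pd2(dba)3, 2-(di-tert-butylphosphino)biphenyl, KF, H2O, DMPU, 100 °C) should give 5-(benzyloxy)-3-chloro-4-methoxy-2-(trimethylsilyl)benzaldehyde F4 with the C-Cl bond intact. Buffered Baeyer-Villiger oxidation (mCPBA, Na2HPO4, CH2Cl2) leads to 5-(benzyloxy)-3-chloro-4-methoxy-2-(trimethylsilyl)phenyl formate F5. Methanolysis (K2CO3 cat., MeOH) leads to 5-(benzyloxy)-3-chloro-4-methoxy-2-(trimethylsilyl)phenol F6, and Tf2O with pyridine in CH2Cl2 at 0 °C leads to 11.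

3. Step 9.
   - What may go wrong: hydrogen may add to the C2-C3 double bond of the pyranone before the C5-Cl bond is fully cleaved. The amine may also slow the benzyl ether cleavage, so that the two reductions do not finish together.
   - Fallback (two separate cleavages without hydrogen gas): it sets out from 18 and rejoins at 19. Homogeneous formate reduction of the aryl chloride (Pd(OAc)2, 2-(di-tert-butylphosphino)biphenyl, HCO2Na, MeOH-THF, 60 °C) should give 7-(benzyloxy)-6-methoxy-3-(3,4,5-trimethoxyphenyl)-4H-chromen-4-one F7. BCl3 with pentamethylbenzene as benzyl cation trap (CH2Cl2, -78 °C) then frees the C7 phenol without touching the methyl ethers and gives 19.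

**Further compounds**

F1 | step 8 | 4-methoxybenzene-1,3-diol | COc1ccc(O)cc1O
F2 | step 8 | 3,4,5-trimethoxyphenylacetic acid | COc1cc(CC(=O)O)cc(OC)c1OC
F3 | step 8 | 1-(2,4-dihydroxy-5-methoxyphenyl)-2-(3,4,5-trimethoxyphenyl)ethan-1-one | COc1cc(C(=O)Cc2cc(OC)c(OC)c(OC)c2)c(O)cc1O
F4 | step 6 | 5-(benzyloxy)-3-chloro-4-methoxy-2-(trimethylsilyl)benzaldehyde | COc1c(Cl)c([Si](C)(C)C)c(C=O)cc1OCc1ccccc1
F5 | step 6 | 5-(benzyloxy)-3-chloro-4-methoxy-2-(trimethylsilyl)phenyl formate | COc1c(Cl)c([Si](C)(C)C)c(OC=O)cc1OCc1ccccc1
F6 | step 6 | 5-(benzyloxy)-3-chloro-4-methoxy-2-(trimethylsilyl)phenol | COc1c(Cl)c([Si](C)(C)C)c(O)cc1OCc1ccccc1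
F7 | step 9 | 7-(benzyloxy)-6-methoxy-3-(3,4,5-trimethoxyphenyl)-4H-chromen-4-one | COc1cc2c(=O)c(-c3cc(OC)c(OC)c(OC)c3)coc2cc1OCc1ccccc1
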